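## Analysis of the target

Target 21 is an open twelve-carbon acyl chain, numbered C1'–C12' from the ketone carbon, joined through C1' to C3 of its only ring, a (6R)-4-hydroxy-6-methyl-5,6-dihydro-2H-pyran-2-one. The chain carries a methyl group at C4' (S), a carboxyl group at C8' (R), a hydroxyl group at C9' (R) and a methyl group at C10' (S), which together with ring carbon C6 (R) makes five stereocentres. C8', C9' and C10' are contiguous: the C7' branch and the C9' hydroxyl are anti when the chain is drawn through the carboxyl carbon (an anti-aldol pattern), and the C9' hydroxyl and the C10' methyl are syn along the C8'–C11' backbone. C4' is separated from this triad by three methylenes and from the ring by C1'–C3', and C6 is remote from both, so no centre can control another domain. The sensitive parts are the enolised β,β'-tricarbonyl unit (acidic, metal-binding, with a lactone that opens under base or nucleophiles), the β-hydroxy acid (retro-aldol, dehydration), and two carboxyl-level termini (C1' and the C8' carboxyl) that must be told apart. The hard part is the anti C8'/C9' pair beside a sec-butyl group whose own centre differs only in methyl versus ethyl, combined with a convergent union of three stereochemical domains. The strategy rests on C7', a plain methylene between the C6' methylene and the carboxyl-bearing C8' methine next to the C9' carbinol: read backwards, C7'=C8'(CO2R)–C9'(OR) is a Baylis–Hillman adduct of an acrylate with an α-branched aldehyde and C6' is a primary alkyl radical, so C8' is created by hydrogen-atom transfer to an ester-stabilised radical under the influence of C9'.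

## Retrosynthetic reasoning

**Protecting groups and the head (C3–C1').** The free acid and the free carbinol of 21 are uncovered last from dibenzyl compound 20 by hydrogenolysis, a neutral operation that the tricarbonyl unit and the β-hydroxy acid tolerate. Cutting C3–C1' of 20 gives chain acid 18 and dihydropyranone 17. This bond is chosen because enolised cyclic 1,3-dicarbonyl compounds of this kind are C-acylated by carboxylic acids through O-acylation and acyl migration, and because the base- and nucleophile-sensitive lactone then enters only after all radical, oxidative and strongly basic chemistry is finished. The forward reaction has to acylate C3 with the C1' carboxyl while the C8' carboxyl stays masked. This fixes the protecting-group pattern: C1' as an acid-labile tert-butyl ester (12 to 18), C8' and C9'–O as benzyl groups.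

**Key disconnection (C6'–C7').** Diester 12 is cut between C6' and C7' into primary iodide 11 and the O-benzyl Baylis–Hillman ester 6. The cut lies between two methylenes, separates the C4' domain from the C8'–C10' triad, and leaves each fragment with only purchasable or catalyst-made stereocentres. In the forward sense the C6' radical adds to the unsubstituted alkene terminus of 6, and the C8' centre is set when the adduct radical takes up hydrogen. A radical is preferred to a polar nucleophile for three reasons. It tolerates both esters. A β-alkoxy radical does not expel the C9' oxygen, whereas an ester enolate would. And the open-chain ester-substituted radical has a defined conformation, so hydrogen is delivered anti to the sec-butyl group, which gives the anti pair. What is gained is one skeletal bond and one stereocentre in the convergent step.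

**Acceptor 6 (C8'–C9').** The benzyl ether and benzyl ester of 6 are traced to hydroxy ester 5 and, by ester exchange, to the activated fluorinated ester 4. Cutting C8'–C9' of 4 gives aldehyde 2 and acrylate 3, a Baylis–Hillman disconnection. It delivers the α-methylene ester and the C9' carbinol in one step, with C9' fixed by an amine catalyst and not by the weakly biased α-centre of 2. Aldehyde 2 comes from alcohol 1 by oxidation, so C10' is bought.

**Radical precursor 11 (C4' from the chiral pool).** Iodide 11 comes from bromide 10 by halide exchange, 10 from acid 9 by esterification, and 9 from (R)-citronellyl bromide 7 by oxidative cleavage of its trisubstituted alkene. The terpene holds the C4' methyl centre two carbons from the halide and three from the alkene, exactly the C6'/C4'/C1' spacing required. Cleaving the isopropylidene group turns the alkene carbon into C1' at the carboxyl oxidation level.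

**Head 17.** Lactone 17 is opened at the ring O–C2 bond to hydroxy keto ester 15, which is cut at C3–C4 into hydroxy ester 13 and acetate 14 (Claisen condensation). C6 of the ring is the purchased carbinol centre of 13, and its C–O bond is never broken.

## Alternatives that were turned down

Alternative 1: C4'–C5' by lithiation–borylation. The primary pinacol boronic ester A2, which has boron on C5' and already holds the C8'–C10' triad, would be homologated with the lithiated, chiral-diamine-complexed carbenoid made from ethyl 2,4,6-triisopropylbenzoate A3. A 1,2-metallate shift of the boronate complex would give the secondary boronic ester A1 with C4' set by the reagent.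
- For: the C4' configuration is reagent-chosen with the high fidelity typical of such shifts, and either epimer is available. On this point it is stronger than the chosen route, whose C4' purity cannot exceed that of terpene-derived 7.
- Against: the key step is spent on a methyl-bearing centre that can be bought. A1 ends at C4', so C1'–C3' with the carboxyl still needs a second stereospecific C–C bond formation at a hindered secondary boronic ester. A strongly basic organolithium meets an ester with an α-hydrogen at C8' in A2. The C8'/C9' anti pair must be solved separately before A2 exists.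
- Comparison: the chosen strategy uses its one strategic bond both to join the halves and to create C8', and obtains C4' in three routine steps.

Alternative 2: C9'–C10' by catalytic syn-crotylboration. The α-branched aldehyde A5, with C8' in place and the carboxyl masked as a benzyloxymethyl group, would react with the (Z)-crotyl pinacol boronate A6 under a chiral phosphoric acid catalyst to give the syn homoallylic alcohol A4. The vinyl group of A4 later becomes the C11'–C12' ethyl group.
- For: C9' and C10' arise together through a closed six-membered transition state under catalyst control. In reliability of the C9' configuration and in expected efficiency this step is stronger than the amine-catalysed Baylis–Hillman step used here.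
- Against: C10' is created although it is available in 1. A5 is an α-stereogenic, enolisable aldehyde whose C8' centre must be set earlier and preserved, and its own facial preference may oppose the catalyst, so the 8',9'-anti relation rests on double stereodifferentiation. C8' is carried at the alcohol oxidation level, which costs a deprotection, two oxidations and protection of the C9' hydroxyl before the head can be attached.
- Comparison: the chosen route carries C8' as an ester from its first C–C bond onward and draws the 8',9' relation from a single adjacent centre.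

Alternative 3: C2'–C3' by dianion alkylation of the acetylated head. The 3-acetyl dihydropyranone A8 would be doubly deprotonated with two equivalents of a lithium amide base and alkylated at the acetyl methyl carbon (C2') by the primary iodide A9, giving the protected target A7 directly.
- For: maximal convergence, no C-acylation or acyl migration, and a shorter end game. On step count after fragment union it is stronger.
- Against: A9 is a β-branched primary iodide (the C4' methyl sits next to the reacting carbon), so substitution is slow and elimination by the hard dianion competes. The second deprotonation of A8 can occur at ring C5, which leads to β-elimination of the lactone oxygen and ring opening. A9 must contain all four chain stereocentres, so the whole stereochemical burden moves into one long linear fragment, and the C8'/C9' problem is not addressed.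
- Comparison: the chosen route keeps strong bases away from the lactone, attaches the head by a mild carbodiimide coupling, and splits the chain into fragments of four and three steps.

Key step: step 8

Assumption: (R)-citronellyl bromide 7 is taken as a purchasable compound, and the head group is written throughout as its 4-hydroxy enol tautomer, as in the target.

## Route

Step 1
Reactants: 1 (S)-2-methylbutan-1-ol
Product: 2 (S)-2-methylbutanal
Conditions: TEMPO (1 mol %), KBr (10 mol %), NaOCl (1.1 equiv), NaHCO3, CH2Cl2/H2O, 0 °C
Reagents that add atoms: none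
Why: Nitroxyl-catalysed hypochlorite oxidation (Anelli oxidation) of a primary alcohol stops at the aldehyde; the buffered two-phase medium at 0 °C should not enolise the α-carbon, so C10' is carried over unchanged, and the volatile aldehyde is used at once.

Step 2
Reactants: 2 (S)-2-methylbutanal; 3 1,1,1,3,3,3-hexafluoropropan-2-yl acrylate
Product: 4 1,1,1,3,3,3-hexafluoropropan-2-yl (3R,4S)-3-hydroxy-4-methyl-2-methylidenehexanoate
Conditions: β-isocupreidine (10 mol %), DMF, −55 °C
Reagents that add atoms: none
Why: Asymmetric Baylis–Hillman reaction: the quinidine-derived amine adds to the activated acrylate, the ammonium enolate adds to the aldehyde with the catalyst hydroxyl organising proton transfer and elimination, and the C8'–C9' bond forms. The 9'R configuration is set by the catalyst, since the methyl/ethyl α-centre of 2 exerts little bias of its own.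

Step 3
Reactants: 4 1,1,1,3,3,3-hexafluoropropan-2-yl (3R,4S)-3-hydroxy-4-methyl-2-methylidenehexanoate
Product: 5 benzyl (3R,4S)-3-hydroxy-4-methyl-2-methylidenehexanoate
Conditions: BnOH (3 equiv), Et3N, DMAP (cat.), CH2Cl2, rt
Reagents that add atoms: benzyl alcohol, OCc1ccccc1
Why: The fluorinated ester is an activated ester, so base-catalysed transesterification (acyl substitution) with benzyl alcohol should proceed at room temperature without touching the carbinol or adding to the α-substituted acrylate.

Step 4
Reactants: 5 benzyl (3R,4S)-3-hydroxy-4-methyl-2-methylidenehexanoate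
Product: 6 benzyl (3R,4S)-3-(benzyloxy)-4-methyl-2-methylidenehexanoate
Conditions: BnOC(=NH)CCl3 (1.5 equiv), TfOH (5 mol %), cyclohexane/CH2Cl2, 0 °C → rt
Reagents that add atoms: benzyl 2,2,2-trichloroacetimidate, ClC(Cl)(Cl)C(=N)OCc1ccccc1
Why: Acid-catalysed O-benzylation with the trichloroacetimidate avoids an alkoxide, which in a Baylis–Hillman adduct would invite retro-aldol cleavage or elimination; the C9'–O bond is not broken, so the configuration is kept.

Step 5
Reactants: 7 (R)-citronellyl bromide
Product: 9 (R)-6-bromo-4-methylhexanoic acid, via (R)-6-bromo-4-methylhexanal 8 (not isolated)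
Conditions: O3, MeCN/H2O (9:1), 0 °C; then NaClO2, NaH2PO4, 0 °C → rt
Reagents that add atoms: ozone, [O-][O+]=O; water, O; sodium chlorite, [Na+].[O-]Cl=O
Why: Ozonolysis in wet acetonitrile gives the aldehyde directly because water intercepts the carbonyl oxide, and chlorite (Pinnick oxidation) converts it to the acid in the same flask, the hydrogen peroxide released in the first stage scavenging hypochlorite. The primary bromide and C4' are inert to both oxidants.

Step 6
Reactants: 9 (R)-6-bromo-4-methylhexanoic acid
Product: 10 tert-butyl (R)-6-bromo-4-methylhexanoate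
Conditions: tBuOC(=NH)CCl3 (2 equiv), BF3·OEt2 (cat.), cyclohexane/CH2Cl2, rt
Reagents that add atoms: tert-butyl 2,2,2-trichloroacetimidate, CC(C)(C)OC(=N)C(Cl)(Cl)Cl
Why: Acid-catalysed tert-butylation of a carboxylic acid by the imidate; no base is present, so the bromide is neither displaced nor eliminated.

Step 7
Reactants: 10 tert-butyl (R)-6-bromo-4-methylhexanoate
Product: 11 tert-butyl (R)-6-iodo-4-methylhexanoate
Conditions: NaI (3 equiv), acetone, reflux
Reagents that add atoms: sodium iodide, [Na+].[I-]
Why: Finkelstein exchange (SN2 at the primary carbon), driven by precipitation of NaBr; the iodide is needed because iodine-atom abstraction stays fast at −78 °C, where bromine abstraction would not.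

Step 8
Reactants: 11 tert-butyl (R)-6-iodo-4-methylhexanoate; 6 benzyl (3R,4S)-3-(benzyloxy)-4-methyl-2-methylidenehexanoate
Product: 12 1-benzyl 9-tert-butyl (2R,6S)-2-[(1R,2S)-1-(benzyloxy)-2-methylbutyl]-6-methylnonanedioate
Conditions: 11 (3 equiv), Bu3SnH (2.5 equiv, syringe pump), Et3B (portions), air, CH2Cl2, −78 °C
Reagents that add atoms: none
Why: Ethyl radicals from Et3B and oxygen abstract iodine from 11; the nucleophilic primary C6' radical adds to the unsubstituted CH2 terminus of the electron-poor 1,1-disubstituted acrylate 6 and forms C6'–C7', and the tertiary ester-stabilised C8' radical then abstracts hydrogen from Bu3SnH, the stannyl radical carrying the chain. The closest known reaction type is the Giese (reductive radical conjugate) addition of alkyl iodides to 2-(1-alkoxyalkyl)acrylates, whose hydrogen-transfer step is the same as in the low-temperature reduction of α-halo-β-alkoxy esters under non-chelating conditions. No ring is closed. The one new stereocentre, C8', is controlled by the adjacent C9' centre: allylic 1,3-strain holds the C9'–H bond in the plane of the radical, eclipsing the ester, so the benzyloxy and sec-butyl groups lie on opposite faces and the stannane approaches anti to the sec-butyl group, which gives 8'R, the 8',9'-anti relation. The step needs three selectivities: regioselectivity, secured because only the CH2 terminus is open and polarity-matched; addition before reduction of the C6' radical, secured by excess 11 and slow addition of the stannane; and facial selectivity, secured by low temperature and the absence of any chelating metal salt, since a Lewis acid such as MgBr2 would bridge the ester and ether oxygens and turn the other face toward the hydrogen donor. The β-benzyloxy group is not expelled from a radical, and C4', C9' and C10' are untouched.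

Step 9
Reactants: 13 ethyl (R)-3-hydroxybutanoate; 14 tert-butyl acetate
Product: 15 tert-butyl (R)-5-hydroxy-3-oxohexanoate
Conditions: 14 (4 equiv), LiN(iPr)2 (4 equiv), THF, −78 °C; then 13, −78 → −30 °C; aq. NH4Cl
Reagents that add atoms: none
Why: Crossed Claisen condensation: excess lithium enolate of 14 first deprotonates the hydroxyl and then acylates at the ethyl ester, and the product is protected from over-addition as its β-keto ester enolate; the carbinol centre is not involved.

Step 10
Reactants: 15 tert-butyl (R)-5-hydroxy-3-oxohexanoate
Product: 17 (6R)-4-hydroxy-6-methyl-5,6-dihydro-2H-pyran-2-one, via (R)-5-hydroxy-3-oxohexanoic acid 16 (not isolated)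
Conditions: TFA, CH2Cl2, rt
Reagents that add atoms: none
Why: Acidolysis of the tert-butyl ester followed by lactonisation of the δ-hydroxy β-keto acid to the six-membered enolised keto lactone, which should outrun decarboxylation at room temperature; the carbinol C–O bond is retained, so C6 stays R.

Step 11
Reactants: 12 1-benzyl 9-tert-butyl (2R,6S)-2-[(1R,2S)-1-(benzyloxy)-2-methylbutyl]-6-methylnonanedioate
Product: 18 (4S,8R)-9-(benzyloxy)-8-[(1R,2S)-1-(benzyloxy)-2-methylbutyl]-4-methyl-9-oxononanoic acid
Conditions: TFA/CH2Cl2 (1:3), 0 °C → rt
Reagents that add atoms: none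
Why: Selective acidolysis of the tert-butyl ester through the tert-butyl cation; benzyl esters and benzyl ethers are stable to these conditions, so only the C1' carboxyl is freed.

Step 12
Reactants: 18 (4S,8R)-9-(benzyloxy)-8-[(1R,2S)-1-(benzyloxy)-2-methylbutyl]-4-methyl-9-oxononanoic acid; 17 (6R)-4-hydroxy-6-methyl-5,6-dihydro-2H-pyran-2-one
Product: 20 benzyl (2R,6S)-2-[(1R,2S)-1-(benzyloxy)-2-methylbutyl]-9-[(6R)-4-hydroxy-6-methyl-2-oxo-5,6-dihydro-2H-pyran-3-yl]-6-methyl-9-oxononanoate, via pyran-4-yl enol ester 19 (not isolated)
Conditions: DCC (1.2 equiv), DMAP (1.2 equiv), CH2Cl2, 0 °C → rt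
Reagents that add atoms: none
Why: Carbodiimide activation first O-acylates the enol (Steglich-type esterification); DMAP then moves the acyl group from oxygen to C3 through an acylpyridinium/enolate pair (Fries-type O→C acyl migration), the standard entry to 3-acyl-4-hydroxypyranones. The hindered C8' benzyl ester and all stereocentres are unaffected.

Step 13
Reactants: 20 benzyl (2R,6S)-2-[(1R,2S)-1-(benzyloxy)-2-methylbutyl]-9-[(6R)-4-hydroxy-6-methyl-2-oxo-5,6-dihydro-2H-pyran-3-yl]-6-methyl-9-oxononanoate
Product: 21 (2R,6S)-2-[(1R,2S)-1-hydroxy-2-methylbutyl]-9-[(6R)-4-hydroxy-6-methyl-2-oxo-5,6-dihydro-2H-pyran-3-yl]-6-methyl-9-oxononanoic acid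
Conditions: H2 (1 atm), Pd/C (10%), EtOAc, rt
Reagents that add atoms: none
Why: Hydrogenolysis removes the benzyl ester and the benzyl ether in one neutral operation; the enolised tricarbonyl unit should not be reduced at atmospheric pressure, and neither the lactone nor the β-hydroxy acid is exposed to acid or base.

## Compound list

1 | (S)-2-methylbutan-1-ol | CC[C@H](C)CO | starting material
2 | (S)-2-methylbutanal | CC[C@H](C)C=O | intermediate
3 | 1,1,1,3,3,3-hexafluoropropan-2-yl acrylate | C=CC(=O)OC(C(F)(F)F)C(F)(F)F | starting material
4 | 1,1,1,3,3,3-hexafluoropropan-2-yl (3R,4S)-3-hydroxy-4-methyl-2-methylidenehexanoate | CC[C@H](C)[C@@H](O)C(=C)C(=O)OC(C(F)(F)F)C(F)(F)F | intermediate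
5 | benzyl (3R,4S)-3-hydroxy-4-methyl-2-methylidenehexanoate | CC[C@H](C)[C@@H](O)C(=C)C(=O)OCc1ccccc1 | intermediate
6 | benzyl (3R,4S)-3-(benzyloxy)-4-methyl-2-methylidenehexanoate | CC[C@H](C)[C@@H](OCc1ccccc1)C(=C)C(=O)OCc1ccccc1 | intermediate
7 | (R)-citronellyl bromide, (6R)-8-bromo-2,6-dimethyloct-2-ene | BrCC[C@H](C)CCC=C(C)C | starting material
8 | (R)-6-bromo-4-methylhexanal | BrCC[C@H](C)CCC=O | intermediate
9 | (R)-6-bromo-4-methylhexanoic acid | BrCC[C@H](C)CCC(=O)O | intermediate
10 | tert-butyl (R)-6-bromo-4-methylhexanoate | BrCC[C@H](C)CCC(=O)OC(C)(C)C | intermediate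
11 | tert-butyl (R)-6-iodo-4-methylhexanoate | ICC[C@H](C)CCC(=O)OC(C)(C)C | intermediate
12 | 1-benzyl 9-tert-butyl (2R,6S)-2-[(1R,2S)-1-(benzyloxy)-2-methylbutyl]-6-methylnonanedioate | CC[C@H](C)[C@@H](OCc1ccccc1)[C@@H](CCC[C@H](C)CCC(=O)OC(C)(C)C)C(=O)OCc1ccccc1 | intermediate
13 | ethyl (R)-3-hydroxybutanoate | CCOC(=O)C[C@@H](C)O | starting material
14 | tert-butyl acetate | CC(=O)OC(C)(C)C | starting material
15 | tert-butyl (R)-5-hydroxy-3-oxohexanoate | C[C@@H](O)CC(=O)CC(=O)OC(C)(C)C | intermediate
16 | (R)-5-hydroxy-3-oxohexanoic acid | C[C@@H](O)CC(=O)CC(=O)O | intermediate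
17 | (6R)-4-hydroxy-6-methyl-5,6-dihydro-2H-pyran-2-one | C[C@@H]1CC(O)=CC(=O)O1 | intermediate
18 | (4S,8R)-9-(benzyloxy)-8-[(1R,2S)-1-(benzyloxy)-2-methylbutyl]-4-methyl-9-oxononanoic acid | CC[C@H](C)[C@@H](OCc1ccccc1)[C@@H](CCC[C@H](C)CCC(=O)O)C(=O)OCc1ccccc1 | intermediate
19 | 1-benzyl 9-[(6R)-6-methyl-2-oxo-5,6-dihydro-2H-pyran-4-yl] (2R,6S)-2-[(1R,2S)-1-(benzyloxy)-2-methylbutyl]-6-methylnonanedioate | CC[C@H](C)[C@@H](OCc1ccccc1)[C@@H](CCC[C@H](C)CCC(=O)OC1=CC(=O)O[C@H](C)C1)C(=O)OCc1ccccc1 | intermediate
20 | benzyl (2R,6S)-2-[(1R,2S)-1-(benzyloxy)-2-methylbutyl]-9-[(6R)-4-hydroxy-6-methyl-2-oxo-5,6-dihydro-2H-pyran-3-yl]-6-methyl-9-oxononanoate | CC[C@H](C)[C@@H](OCc1ccccc1)[C@@H](CCC[C@H](C)CCC(=O)C1=C(O)C[C@@H](C)OC1=O)C(=O)OCc1ccccc1 | intermediate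
21 | (2R,6S)-2-[(1R,2S)-1-hydroxy-2-methylbutyl]-9-[(6R)-4-hydroxy-6-methyl-2-oxo-5,6-dihydro-2H-pyran-3-yl]-6-methyl-9-oxononanoic acid | CC[C@H](C)[C@@H](O)[C@@H](CCC[C@H](C)CCC(=O)C1=C(O)C[C@@H](C)OC1=O)C(=O)O | target

## Step count and risks

Total step count: 13. Longest linear sequence: 8 steps (steps 1–4, 8, 11, 12, 13).

**Step 8 (key step).** The most likely failure is insufficient facial selectivity in the hydrogen transfer, because the benzyloxy and sec-butyl groups may not be differentiated strongly enough. The problem would worsen if the temperature had to be raised because the primary radical is reduced by the stannane before it adds at −78 °C. Separation of the C8' epimers would be difficult.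

The fallback sets C8' by C–C bond formation on a chelated dianion instead of by hydrogen delivery; it sets out from 2 and 11 and returns at 12. A catalytic asymmetric Mukaiyama acetate aldol reaction of 2 with 1-(benzyloxy)-1-(trimethylsilyloxy)ethene is run with Ti(OiPr)4, a binaphthyl-derived tridentate Schiff-base ligand and 3,5-di-tert-butylsalicylic acid, the ligand enantiomer being chosen for the 3S carbinol. It should give the silylated aldol adduct benzyl (3S,4S)-4-methyl-3-[(trimethylsilyl)oxy]hexanoate F1, which Bu4NF in the work-up converts to benzyl (3S,4S)-3-hydroxy-4-methylhexanoate F2. The dianion of F2 (LiN(iPr)2, 2.2 equiv, THF, −78 → −20 °C) is allylated with allyl bromide anti to the alkoxide-bearing carbon (Fráter–Seebach alkylation) to give the anti-allylated hydroxy ester benzyl (2R,3R,4S)-3-hydroxy-4-methyl-2-(prop-2-en-1-yl)hexanoate F3. Benzylation as in step 4 gives the benzyl ether benzyl (2R,3R,4S)-3-(benzyloxy)-4-methyl-2-(prop-2-en-1-yl)hexanoate F4. In parallel, 11 is dehydrohalogenated (KOtBu, THF, 0 °C) to tert-butyl (R)-4-methylhex-5-enoate F5. Cross-metathesis of F4 with an excess of F5 (second-generation Hoveyda–Grubbs catalyst, CH2Cl2, 40 °C) gives the C5'–C6' alkene 1-benzyl 9-tert-butyl (2R,4E,6R)-2-[(1R,2S)-1-(benzyloxy)-2-methylbutyl]-6-methylnon-4-enedioate F6. Diimide (2-nitrobenzenesulfonylhydrazide, Et3N) then saturates the alkene without touching the benzyl groups and gives 12.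

**Step 2.** The most likely failure is low conversion with the α-branched aldehyde, part of which is also diverted into a second addition that ends in a dioxanone. Slow epimerisation at the α-carbon of 2 during a long reaction with an amine would erode the C10' configuration.

The fallback takes C9' from an aldol catalyst and adds the methylene group afterwards; it sets out from 2 and returns at 5. The silylated aldol adduct benzyl (3S,4S)-4-methyl-3-[(trimethylsilyl)oxy]hexanoate F1 and benzyl (3S,4S)-3-hydroxy-4-methylhexanoate F2 are made as described under step 8. The dianion of F2 (LiN(iPr)2, THF) is aminomethylated with dimethylmethyleneammonium iodide to the Mannich base benzyl (3R,4S)-2-[(dimethylamino)methyl]-3-hydroxy-4-methylhexanoate F7. Methyl iodide converts it to the quaternary salt [(3R,4S)-2-(benzyloxycarbonyl)-3-hydroxy-4-methylhexyl]trimethylammonium iodide F8. DBU then induces elimination of trimethylamine and gives 5.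

**Step 4.** The most likely failure is sluggish alkylation of the hindered, electron-poor allylic carbinol, so that the imidate is consumed by rearrangement or self-condensation first. Acid-induced allylic transposition of the oxygen is a second possibility.

The fallback forms the O–CH2Ph bond by reduction, not by alkylation; it sets out from 5 and returns at 6. Compound 5 is silylated (TMSCl, imidazole) to the trimethylsilyl ether benzyl (3R,4S)-4-methyl-2-methylidene-3-[(trimethylsilyl)oxy]hexanoate F9. Reductive etherification of F9 with benzaldehyde and Et3SiH under catalytic TMSOTf (CH2Cl2, −78 °C) reduces the intermediate oxocarbenium ion and gives the benzyl ether 6.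

**Step 12.** The most likely failure is that the reaction stops at enol ester 19, because the O→C acyl shift of a long aliphatic acyl group is slow, with loss of activated acid by rearrangement to an N-acylurea.

The fallback builds the ring onto the chain instead of acylating the ring; it sets out from 18 (with 13) and returns at 20. Acid 18 is condensed with Meldrum's acid (DCC, DMAP, CH2Cl2) to the acyl Meldrum's acid benzyl (2R,6S)-2-[(1R,2S)-1-(benzyloxy)-2-methylbutyl]-9-(2,2-dimethyl-4,6-dioxo-1,3-dioxan-5-ylidene)-9-hydroxy-6-methylnonanoate F10. Heating F10 with 13 (toluene, 80 °C) gives, through the acyl ketene, the β-keto ester 1-benzyl 11-[(2R)-4-ethoxy-4-oxobutan-2-yl] (2R,6S)-2-[(1R,2S)-1-(benzyloxy)-2-methylbutyl]-6-methyl-9-oxoundecanedioate F11. Dieckmann cyclisation of the active methylene of F11 onto the ethyl ester (KOtBu, tBuOH/THF, 0 °C) closes the lactone ring and gives 20.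

## Further compounds

F1 | step 8 | benzyl (3S,4S)-4-methyl-3-[(trimethylsilyl)oxy]hexanoate | CC[C@H](C)[C@@H](O[Si](C)(C)C)CC(=O)OCc1ccccc1
F2 | step 8 | benzyl (3S,4S)-3-hydroxy-4-methylhexanoate | CC[C@H](C)[C@@H](O)CC(=O)OCc1ccccc1
F3 | step 8 | benzyl (2R,3R,4S)-3-hydroxy-4-methyl-2-(prop-2-en-1-yl)hexanoate | CC[C@H](C)[C@@H](O)[C@@H](CC=C)C(=O)OCc1ccccc1
F4 | step 8 | benzyl (2R,3R,4S)-3-(benzyloxy)-4-methyl-2-(prop-2-en-1-yl)hexanoate | CC[C@H](C)[C@@H](OCc1ccccc1)[C@@H](CC=C)C(=O)OCc1ccccc1
F5 | step 8 | tert-butyl (R)-4-methylhex-5-enoate | C=C[C@H](C)CCC(=O)OC(C)(C)C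
F6 | step 8 | 1-benzyl 9-tert-butyl (2R,4E,6R)-2-[(1R,2S)-1-(benzyloxy)-2-methylbutyl]-6-methylnon-4-enedioate | CC[C@H](C)[C@@H](OCc1ccccc1)[C@@H](C/C=C/[C@H](C)CCC(=O)OC(C)(C)C)C(=O)OCc1ccccc1
F7 | step 2 | benzyl (3R,4S)-2-[(dimethylamino)methyl]-3-hydroxy-4-methylhexanoate (C2 epimers) | CC[C@H](C)[C@@H](O)C(CN(C)C)C(=O)OCc1ccccc1
F8 | step 2 | [(3R,4S)-2-(benzyloxycarbonyl)-3-hydroxy-4-methylhexyl]trimethylammonium iodide (C2 epimers) | CC[C@H](C)[C@@H](O)C(C[N+](C)(C)C)C(=O)OCc1ccccc1.[I-]
F9 | step 4 | benzyl (3R,4S)-4-methyl-2-methylidene-3-[(trimethylsilyl)oxy]hexanoate | CC[C@H](C)[C@@H](O[Si](C)(C)C)C(=C)C(=O)OCc1ccccc1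
F10 | step 12 | benzyl (2R,6S)-2-[(1R,2S)-1-(benzyloxy)-2-methylbutyl]-9-(2,2-dimethyl-4,6-dioxo-1,3-dioxan-5-ylidene)-9-hydroxy-6-methylnonanoate | CC[C@H](C)[C@@H](OCc1ccccc1)[C@@H](CCC[C@H](C)CCC(O)=C1C(=O)OC(C)(C)OC1=O)C(=O)OCc1ccccc1
F11 | step 12 | 1-benzyl 11-[(2R)-4-ethoxy-4-oxobutan-2-yl] (2R,6S)-2-[(1R,2S)-1-(benzyloxy)-2-methylbutyl]-6-methyl-9-oxoundecanedioate | CC[C@H](C)[C@@H](OCc1ccccc1)[C@@H](CCC[C@H](C)CCC(=O)CC(=O)O[C@H](C)CC(=O)OCC)C(=O)OCc1ccccc1
A1 | alternative 1 | tert-butyl (2R,6S)-2-[(1R,2S)-1-[(tert-butyldimethylsilyl)oxy]-2-methylbutyl]-6-(4,4,5,5-tetramethyl-1,3,2-dioxaborolan-2-yl)heptanoate | CC[C@H](C)[C@@H](O[Si](C)(C)C(C)(C)C)[C@@H](CCC[C@H](C)B1OC(C)(C)C(C)(C)O1)C(=O)OC(C)(C)C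
A2 | alternative 1 | tert-butyl (2R)-2-[(1R,2S)-1-[(tert-butyldimethylsilyl)oxy]-2-methylbutyl]-5-(4,4,5,5-tetramethyl-1,3,2-dioxaborolan-2-yl)pentanoate | CC[C@H](C)[C@@H](O[Si](C)(C)C(C)(C)C)[C@@H](CCCB1OC(C)(C)C(C)(C)O1)C(=O)OC(C)(C)C
A3 | alternative 1 | ethyl 2,4,6-triisopropylbenzoate | CCOC(=O)c1c(C(C)C)cc(C(C)C)cc1C(C)C
A4 | alternative 2 | methyl (4S,8S,9R,10S)-8-[(benzyloxy)methyl]-9-hydroxy-4,10-dimethyldodec-11-enoate | C=C[C@H](C)[C@@H](O)[C@@H](CCC[C@H](C)CCC(=O)OC)COCc1ccccc1
A5 | alternative 2 | methyl (4S,8S)-8-[(benzyloxy)methyl]-4-methyl-9-oxononanoate | O=C[C@@H](CCC[C@H](C)CCC(=O)OC)COCc1ccccc1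
A6 | alternative 2 | (Z)-crotyl pinacol boronate | C/C=C\CB1OC(C)(C)C(C)(C)O1
A7 | alternative 3 | tert-butyl (2R,6S)-2-[(1R,2S)-1-[(tert-butyldimethylsilyl)oxy]-2-methylbutyl]-9-[(6R)-4-hydroxy-6-methyl-2-oxo-5,6-dihydro-2H-pyran-3-yl]-6-methyl-9-oxononanoate | CC[C@H](C)[C@@H](O[Si](C)(C)C(C)(C)C)[C@@H](CCC[C@H](C)CCC(=O)C1=C(O)C[C@@H](C)OC1=O)C(=O)OC(C)(C)C
A8 | alternative 3 | (6R)-3-acetyl-4-hydroxy-6-methyl-5,6-dihydro-2H-pyran-2-one | CC(=O)C1=C(O)C[C@@H](C)OC1=O
A9 | alternative 3 | tert-butyl (2R,6S)-2-[(1R,2S)-1-[(tert-butyldimethylsilyl)oxy]-2-methylbutyl]-7-iodo-6-methylheptanoate | CC[C@H](C)[C@@H](O[Si](C)(C)C(C)(C)C)[C@@H](CCC[C@H](C)CI)C(=O)OC(C)(C)C
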